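## Retrosynthetic overview

1. Feature: the oxolane O–C11(CH3)–C12–C13–C14 carries C7 (on quaternary C11) and C15 (on C14) on the same face. It is therefore a 7-oxanorbornene whose C7=C15 bridge has been cut, made from 2,4-dimethylfuran plus a C12–C13 acrylimide by a catalytic asymmetric Diels–Alder reaction.
2. The C7=C15 bridge is cleaved in three stages: dihydroxylation, removal of the C12 carboxyl on the saturated bicycle, then periodate. This gives the C7 aldehyde and C15 methyl ketone. C15 becomes CMe2OAc and C7 becomes an (E)-allylboronate C7=C8–C9.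
3. C6–C7 comes from anti-selective allylboration of crotonaldehyde, which sets C6 and C7. C9–C10–C1 comes from a carbonylative B-alkyl Suzuki coupling. Metathesis at C1=C5 closes the seven-membered ring as a 4-silyloxycycloheptenone.
4. C4–C5 and C1–C2 come from anti,anti conjugate addition/allylation on that enone, which fixes the ring fusion. A second metathesis (C3=C4) closes the cyclopentene. C10 methylenation and desilylation finish the route.
5. Ring order: oxolane (as oxanorbornene), then cycloheptenone, then cyclopentene.

Key step: step 1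

Numbering: seven-membered ring C1, C5, C6(OH), C7, C8, C9, C10(=CH2); five-membered ring C1–C2–C3=C4(CH3)–C5; oxolane O–C11(CH3)–C12–C13–C14; C15 is the acetoxy carbon.

Assumption (stereochemistry as read from the SMILES): H-1 and H-5 lie on opposite faces (trans-fused hydroazulene). The 6-OH is cis to C11 on C7 and trans to C4 on C5. The absolute configuration is 1R,5S,6S,7R,11R,14S, and the route is planned for exactly this isomer.

Remark: the C12 carboxyl is removed only after the C7=C15 alkene has been dihydroxylated. A C12 radical next to that alkene would close onto C7 (norbornenyl-to-nortricyclyl rearrangement).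

## Route

Step 1
Reactants: 1 2,4-dimethylfuran; 2 3-acryloyl-1,3-oxazolidin-2-one
Product: 3 endo adduct 3-[(1S,2S,4S)-1,5-dimethyl-7-oxabicyclo[2.2.1]hept-5-ene-2-carbonyl]-1,3-oxazolidin-2-one (bridgehead C1 = C11, bridgehead C4 = C14, C6=C5 = C7=C15, C2 = C12)
Conditions: Cu(SbF6)2·(S,S)-t-Bu-box (10 mol %, from CuCl2, AgSbF6 and 2,2'-isopropylidenebis[(4S)-4-tert-butyl-2-oxazoline]), 1 (2 equiv), 4 Å MS, CH2Cl2, −78 °C; cold filtration through silica gel
Reagents that add atoms: none
Why: The divalent copper bis(oxazoline) complex binds both imide carbonyls of 2 in a square-planar chelate, locks the acryloyl group s-cis and lowers its LUMO, so the electron-rich furan adds across its C2/C5 in a concerted, asynchronous, normal-demand [4+2] cycloaddition; the closest known reaction is the same catalyst system with parent furan and 2. One intermolecular suprafacial–suprafacial event forms C11–C12 and C13–C14, closing the carbocycle C11–C12–C13–C14–C15–C7 and, across the oxygen bridge, the five-membered ring O–C11–C12–C13–C14 that is kept to the end. C11 and C14 are set together: the bridge forces their cis relation, and the tert-butyl group of the (S,S)-ligand covers one face of the bound dienophile and fixes their absolute sense (the sense drawn is the one expected by analogy with furan), while endo C12 is a transient centre erased in step 4. Regiochemistry must place the acyl-bearing carbon next to the methylated bridgehead: the ortho effect of the 2-methyl and the para effect of the 4-methyl both put the largest HOMO coefficient at the unsubstituted furan C5, which bonds to the acrylate β-carbon. The cycloaddition must also outrun conjugate (Friedel–Crafts type) alkylation at furan C5, cycloreversion and opening of the tertiary allylic C11–O bond, which is why it is run at −78 °C and the Lewis acid is removed before warming.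

Step 2
Reactants: 3 endo adduct
Product: 4 exo,exo-diol imide 3-[5,6-exo-dihydroxy-1,5-dimethyl-7-oxabicyclo[2.2.1]heptane-2-endo-carbonyl]-1,3-oxazolidin-2-one
Conditions: OsO4 (2 mol %), NMO, acetone–H2O, 0 °C → rt
Reagents that add atoms: N-methylmorpholine N-oxide, C[N+]1([O-])CCOCC1; water, O
Why: Catalytic OsO4 syn-dihydroxylation takes place on the exo (oxygen-bridge) face of the strained C7=C15 bond, which blocks cycloreversion at once and prepares the glycol cleavage; the two new carbinol centres are transient.

Step 3
Reactants: 4 exo,exo-diol imide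
Product: 6 5,6-exo-dihydroxy-1,5-dimethyl-7-oxabicyclo[2.2.1]heptane-2-endo-carboxylic acid, via lithium percarboxylate 5 (not isolated)
Conditions: LiOH, H2O2, THF–H2O, 0 °C; Na2SO3; HCl to pH 2, NaCl-saturated, EtOAc extraction
Reagents that add atoms: hydrogen peroxide, OO (as LiOOH); lithium hydroxide, [Li+].[OH-] (lithium kept only in 5)
Why: In this hydroperoxide-mediated imide cleavage the small α-effect nucleophile attacks the exocyclic acyl carbonyl and sulfite reduces the percarboxylate, leaving C11 and C14 untouched, and any epimerisation at C12 is without consequence.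

Step 4
Reactants: 6 diol acid
Product: 8 1,3-dimethyl-7-oxabicyclo[2.2.1]heptane-2,3-exo-diol (C12 now CH2), via thiohydroxamate ester 7 (not isolated)
Conditions: DCC, 1-hydroxypyridine-2(1H)-thione, CH2Cl2, 0 °C, dark; then t-BuSH, hν (tungsten lamp), rt
Reagents that add atoms: 1-hydroxypyridine-2(1H)-thione, ON1C=CC=CC1=S (kept only in 7)
Why: In this Barton reductive decarboxylation the secondary C12 radical has no π-bond within reach in the saturated bicycle and is simply quenched by the thiol, and the N-hydroxy compound is acylated much faster than the hindered exo alcohols in the absence of DMAP.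

Step 5
Reactants: 8 bicyclic diol
Product: 9 (2R,5S)-5-acetyl-2-methyloxolane-2-carbaldehyde (formyl on C11 and acetyl on C14 cis)
Conditions: NaIO4 on silica gel, CH2Cl2, rt; filtrate used directly
Reagents that add atoms: none
Why: In this Malaprade glycol cleavage the rigid eclipsed exo-diol forms the cyclic periodate ester easily, and breaking C7–C15 leaves C7 and C15 necessarily cis on the oxolane, with C11 quaternary and C14 never exposed to base.

Step 6
Reactants: 9 keto aldehyde
Product: 10 ethyl (E)-3-[(2R,5S)-5-acetyl-2-methyloxolan-2-yl]prop-2-enoate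
Conditions: Ph3P=CHCO2Et, CH2Cl2, rt → 40 °C
Reagents that add atoms: (ethoxycarbonylmethylene)triphenylphosphorane, CCOC(=O)C=P(c1ccccc1)(c1ccccc1)c1ccccc1
Why: In this Wittig olefination the stabilised ylide reacts with the aldehyde but not with the methyl ketone, gives the E-alkene C7=C8, and is neutral enough to spare the epimerisable C14.

Step 7
Reactants: 10 keto enoate
Product: 11 ethyl (E)-3-[(2R,5S)-5-(2-hydroxypropan-2-yl)-2-methyloxolan-2-yl]prop-2-enoate
Conditions: MeMgBr (1.1 equiv), THF, −78 °C; H2O
Reagents that add atoms: methylmagnesium bromide, C[Mg]Br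
Why: In this Grignard addition the chelation-activated α-alkoxy ketone reacts at −78 °C much faster than the enoate, whose β-carbon is shielded by quaternary C11, and C15 carries two methyls so no stereocentre arises.

Step 8
Reactants: 11 hydroxy enoate
Product: 12 (E)-3-[(2R,5S)-5-(2-hydroxypropan-2-yl)-2-methyloxolan-2-yl]prop-2-en-1-ol
Conditions: i-Bu2AlH (3.3 equiv), CH2Cl2, −78 °C; aq. Rochelle salt
Reagents that add atoms: none
Why: i-Bu2AlH effects a standard 1,2-reduction of the enoate to the allylic alcohol with retention of the E-geometry.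

Step 9
Reactants: 12 diol
Product: 13 diacetate (E)-3-[(2R,5S)-5-(2-acetoxypropan-2-yl)-2-methyloxolan-2-yl]prop-2-en-1-yl acetate
Conditions: Ac2O, Et3N, DMAP, CH2Cl2, rt → 40 °C
Reagents that add atoms: acetic anhydride, CC(=O)OC(C)=O
Why: One DMAP-catalysed acylation installs both the tertiary C15 acetate of the target and the allylic leaving group at C9.

Step 10
Reactants: 13 diacetate
Product: 14 (E)-allylboronate 2-[(2S,5R)-5-methyl-5-[(E)-3-(4,4,5,5-tetramethyl-1,3,2-dioxaborolan-2-yl)prop-1-enyl]oxolan-2-yl]propan-2-yl acetate
Conditions: B2pin2, Pd2(dba)3 (2.5 mol %), DMSO, 50 °C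
Reagents that add atoms: bis(pinacolato)diboron, CC1(C)OB(OC1(C)C)B1OC(C)(C)C(C)(C)O1
Why: In this Miyaura-type allylic borylation zerovalent palladium ionises only the allylic acetate, and boron is delivered to the unhindered terminus C9 of the syn π-allyl complex, giving the linear E-boronate while the tertiary acetate is inert.

Step 11
Reactants: 14 (E)-allylboronate; 15 (E)-but-2-enal
Product: 17 (6S,7R,11R,14S)-dienol 2-[(2S,5R)-5-[(3R,4S,5E)-4-hydroxyhepta-1,5-dien-3-yl]-5-methyloxolan-2-yl]propan-2-yl acetate, via O-boryl ether 16 (not isolated)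
Conditions: (R)-TRIP (3,3'-bis(2,4,6-triisopropylphenyl)-BINOL hydrogen phosphate, 10 mol %), 4 Å MS, toluene, −30 °C → rt; aqueous work-up
Reagents that add atoms: none
Why: In this Brønsted-acid-catalysed allylboration the closed Zimmerman–Traxler chair translates the E-geometry into the anti C6/C7 relation (cis once both carbons are in the ring), and the (R)-phosphoric acid is expected, by analogy with simple aldehydes, to direct attack to the Re face of 15 and so fix 6S and hence 7R (the antipodal acid would be used if the sense proves opposite).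

Step 12
Reactants: 17 dienol
Product: 18 triethylsilyl ether of 17
Conditions: TESOTf, 2,6-lutidine, CH2Cl2, −78 → 0 °C
Reagents that add atoms: triethylsilyl triflate, CC[Si](CC)(CC)OS(=O)(=O)C(F)(F)F
Why: The silyl triflate silylates the hindered secondary alcohol, and the ether later shields the β-face of the enone and is removable without touching the acetate.

Step 13
Reactants: 18 silyl ether
Product: 20 dienone (C1 vinyl ketone at C10, E-propenyl at C6), via B-alkyl-9-BBN 19 (not isolated)
Conditions: 9-BBN, THF, 0 °C → rt; then CH2=CHI, Pd(PPh3)4 (5 mol %), K3PO4, CO (1 atm), THF–benzene, rt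
Reagents that add atoms: 9-BBN, [H]B1C2CCCC1CCC2 (boron unit kept only in 19); carbon monoxide, [C-]#[O+]; vinyl iodide, C=CI
Why: 9-BBN hydroborates the terminal C8=C9 vinyl group far faster than the internal propenyl group, and the acylpalladium species formed from vinyl iodide and CO is alkylated by the borane in a carbonylative Suzuki–Miyaura coupling, a known route from 9-alkyl-9-BBN reagents and iodoalkenes to enones.

Step 14
Reactants: 20 dienone
Product: 21 (6S,7R)-cyclohept-2-enone: C10 ketone, C1=C5 alkene, C6 OTES and C7 oxolanyl cis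
Conditions: second-generation Hoveyda–Grubbs catalyst (H2IMes)Cl2Ru(=CH-C6H4-2-OiPr) (5 mol %), CH2Cl2 (2 mM), 40 °C
Reagents that add atoms: none
Why: In this ring-closing metathesis the catalyst loads on the propenyl group and closes onto the vinyl ketone, the only two alkenes present, giving a seven-membered enone with loss of propene and no change at C6 or C7.

Step 15
Reactants: 21 cycloheptenone
Product: 23 (1R,5S,6S,7R)-2-allyl-3-isopropenylcycloheptanone (allyl on C1, isopropenyl on C5), via magnesium enolate 22 (not isolated)
Conditions: CH2=C(CH3)MgBr (2.4 equiv), CuI (1.2 equiv), THF, −40 → −78 °C; 21, −78 °C; then allyl iodide, HMPA, −78 → −20 °C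
Reagents that add atoms: isopropenylmagnesium bromide, C=C(C)[Mg]Br; allyl iodide, C=CCI
Why: In this cuprate conjugate addition with enolate alkylation (vicinal difunctionalisation) the cuprate attacks C5 anti to the adjacent C6 silyloxy group (the C7 oxolanyl group lies on the same face), and the regiodefined enolate is allylated at C1 anti to the new isopropenyl group, so C4 and C2 end up trans as the ring fusion requires; trans-2,3-disubstitution should also be the more stable arrangement at the epimerisable C1.

Step 16
Reactants: 23 allyl isopropenyl ketone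
Product: 24 trans-fused hydroazulenone (C10 ketone, C3=C4(CH3), C6 OTES)
Conditions: second-generation Grubbs catalyst (H2IMes)(PCy3)Cl2Ru=CHPh (5 mol %), CH2Cl2, 40 °C
Reagents that add atoms: none
Why: Ring-closing metathesis of the allyl and isopropenyl groups, the only alkenes present, forms the trisubstituted C3=C4 bond of the cyclopentene under neutral conditions that leave C1 and C5 unchanged.

Step 17
Reactants: 24 hydroazulenone
Product: 25 C10-methylene compound (triethylsilyl ether of the target)
Conditions: Zn, CH2Br2, TiCl4 (reagent pre-aged in THF at 5 °C), CH2Cl2, 0 °C → rt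
Reagents that add atoms: dibromomethane, BrCBr
Why: The non-basic gem-dimetal reagent of the Takai–Lombardo methylenation converts enolisable ketones without epimerising the α-centre C1 and does not attack esters.

Step 18
Reactants: 25 silyl ether
Product: 26 target
Conditions: HF·pyridine, pyridine, THF, 0 °C
Reagents that add atoms: none
Why: Buffered fluoride desilylation frees the C6 hydroxyl while the tertiary acetate, the exocyclic methylene and the trisubstituted alkene are left alone.

## Compound list

1 | 2,4-dimethylfuran | Cc1cc(C)co1 | starting material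
2 | 3-acryloyl-1,3-oxazolidin-2-one | C=CC(=O)N1CCOC1=O | starting material
3 | endo Diels–Alder adduct | CC1=C[C@@]2(C)[C@@H](C(=O)N3CCOC3=O)C[C@@H]1O2 | intermediate
4 | exo,exo-diol imide | C[C@@]1(O)[C@H](O)[C@@]2(C)[C@@H](C(=O)N3CCOC3=O)C[C@@H]1O2 | intermediate
5 | lithium percarboxylate | C[C@@]1(O)[C@H](O)[C@@]2(C)[C@@H](C(=O)O[O-])C[C@@H]1O2.[Li+] | intermediate
6 | diol acid | C[C@@]1(O)[C@H](O)[C@@]2(C)[C@@H](C(=O)O)C[C@@H]1O2 | intermediate
7 | thiohydroxamate (Barton) ester | C[C@@]1(O)[C@H](O)[C@@]2(C)[C@@H](C(=O)ON3C=CC=CC3=S)C[C@@H]1O2 | intermediate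
8 | decarboxylated bicyclic diol | C[C@@]1(O)[C@H](O)[C@@]2(C)CC[C@@H]1O2 | intermediate
9 | (2R,5S)-5-acetyl-2-methyloxolane-2-carbaldehyde | O=C[C@@]1(C)CC[C@@H](C(C)=O)O1 | intermediate
10 | keto enoate | CCOC(=O)/C=C/[C@@]1(C)CC[C@@H](C(C)=O)O1 | intermediate
11 | hydroxy enoate | CCOC(=O)/C=C/[C@@]1(C)CC[C@@H](C(C)(C)O)O1 | intermediate
12 | allylic alcohol/tertiary alcohol diol | OC/C=C/[C@@]1(C)CC[C@@H](C(C)(C)O)O1 | intermediate
13 | diacetate | CC(=O)OC/C=C/[C@@]1(C)CC[C@@H](C(C)(C)OC(C)=O)O1 | intermediate
14 | (E)-allylboronate | CC1(C)OB(C/C=C/[C@@]2(C)CC[C@@H](C(C)(C)OC(C)=O)O2)OC1(C)C | intermediate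
15 | (E)-but-2-enal | C/C=C/C=O | starting material
16 | O-pinacolboryl ether of 17 | C=C[C@@H]([C@@]1(C)CC[C@@H](C(C)(C)OC(C)=O)O1)[C@@H](OB1OC(C)(C)C(C)(C)O1)/C=C/C | intermediate
17 | (6S,7R)-dienol | C=C[C@@H]([C@@]1(C)CC[C@@H](C(C)(C)OC(C)=O)O1)[C@@H](O)/C=C/C | intermediate
18 | triethylsilyl ether of 17 | C=C[C@@H]([C@@]1(C)CC[C@@H](C(C)(C)OC(C)=O)O1)[C@@H](O[Si](CC)(CC)CC)/C=C/C | intermediate
19 | B-alkyl-9-BBN | B1(C2CCCC1CCC2)CC[C@@H]([C@@]3(C)CC[C@@H](C(C)(C)OC(C)=O)O3)[C@@H](O[Si](CC)(CC)CC)/C=C/C | intermediate
20 | dienone | C=CC(=O)CC[C@@H]([C@@]1(C)CC[C@@H](C(C)(C)OC(C)=O)O1)[C@@H](O[Si](CC)(CC)CC)/C=C/C | intermediate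
21 | cycloheptenone | O=C1CC[C@@H]([C@@]2(C)CC[C@@H](C(C)(C)OC(C)=O)O2)[C@@H](O[Si](CC)(CC)CC)C=C1 | intermediate
22 | bromomagnesium enolate | Br[Mg]OC1=C[C@@H](C(C)=C)[C@H](O[Si](CC)(CC)CC)[C@H]([C@@]2(C)CC[C@@H](C(C)(C)OC(C)=O)O2)CC1 | intermediate
23 | trans-2-allyl-3-isopropenylcycloheptanone | O=C1CC[C@@H]([C@@]2(C)CC[C@@H](C(C)(C)OC(C)=O)O2)[C@@H](O[Si](CC)(CC)CC)[C@H](C(C)=C)[C@H]1CC=C | intermediate
24 | trans-fused hydroazulenone | O=C1CC[C@@H]([C@@]2(C)CC[C@@H](C(C)(C)OC(C)=O)O2)[C@@H](O[Si](CC)(CC)CC)[C@@H]2C(C)=CC[C@@H]12 | intermediate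
25 | triethylsilyl ether of the target | C=C1CC[C@@H]([C@@]2(C)CC[C@@H](C(C)(C)OC(C)=O)O2)[C@@H](O[Si](CC)(CC)CC)[C@@H]2C(C)=CC[C@@H]12 | intermediate
26 | CNP0302132.3 | C=C1CC[C@@H]([C@@]2(C)CC[C@@H](C(C)(C)OC(C)=O)O2)[C@@H](O)[C@@H]2C(C)=CC[C@@H]12 | target

## Step count and risks

Total step count: 18. Longest linear sequence: 18 steps (from 1 and 2).

**Step 1.** Three processes may compete. The activated imide may alkylate the free furan C5 by conjugate addition instead of cycloadding. The adduct may revert or lose enantiopurity on warming. The Lewis acid may open the tertiary allylic C11–O bridge.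

The fallback removes the Lewis acid and moves stereocontrol to a covalent auxiliary. It sets out from 1, which is combined with commercial (S)-3-acryloyl-4-benzyl-1,3-oxazolidin-2-one (C=CC(=O)N1[C@@H](Cc2ccccc2)COC1=O) in CH2Cl2 at about 12 kbar and room temperature. The diastereomeric adducts are separated by crystallisation or chromatography to give the benzyl-substituted endo adduct F1. OsO4/NMO converts this into its exo-diol F2. LiOH/H2O2 followed by sulfite then brings the sequence back to the route at 6.

**Step 11.** The γ-carbon C7 is neopentyl-like, so addition may be slow. Facial selectivity may be poor if the catalyst and the C11 stereocentre oppose each other.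

The fallback separates the stereoisomers after bond formation instead of controlling the face during it. It sets out from 14 and 15, which are heated in toluene without catalyst. The chair transition state still enforces the anti relation, so 16 forms together with the diastereomeric boryl ether F3. Hydrolysis gives 17 and the (6R,7S)-dienol F4.

A Sharpless kinetic resolution follows (Ti(OiPr)4, L-(+)-DIPT, t-BuOOH, 4 Å MS, CH2Cl2, −20 °C). It should epoxidise the fast-reacting carbinol F4 to the erythro epoxy alcohol F5. The slow-reacting 17 is recovered by chromatography, where the fallback rejoins the route.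

**Step 13.** Direct, non-carbonylative coupling may compete. The vinyl ketone may be lost by polymerisation or conjugate addition in the basic coupling medium.

The fallback builds C10 by hydroformylation instead of CO insertion at palladium. It sets out from 18. Rh(acac)(CO)2/BIPHEPHOS under CO/H2 (toluene, 60 °C) converts only the terminal vinyl group into the linear aldehyde F6. Vinylmagnesium bromide at −78 °C gives the allylic alcohol F7 (both C10 epimers). Dess–Martin periodinane oxidises this to 20, where the route continues.

## Further compounds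

F1 | step 1 | benzyl-substituted endo adduct | CC1=C[C@@]2(C)[C@@H](C(=O)N3[C@@H](Cc4ccccc4)COC3=O)C[C@@H]1O2
F2 | step 1 | exo-diol of F1 | C[C@@]1(O)[C@H](O)[C@@]2(C)[C@@H](C(=O)N3[C@@H](Cc4ccccc4)COC3=O)C[C@@H]1O2
F3 | step 11 | diastereomeric (6R,7S) boryl ether | C=C[C@H]([C@@]1(C)CC[C@@H](C(C)(C)OC(C)=O)O1)[C@H](OB1OC(C)(C)C(C)(C)O1)/C=C/C
F4 | step 11 | (6R,7S)-dienol | C=C[C@H]([C@@]1(C)CC[C@@H](C(C)(C)OC(C)=O)O1)[C@H](O)/C=C/C
F5 | step 11 | erythro epoxy alcohol from F4 | C=C[C@H]([C@@]1(C)CC[C@@H](C(C)(C)OC(C)=O)O1)[C@H](O)[C@@H]2O[C@H]2C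
F6 | step 13 | linear C10 aldehyde | O=CCC[C@@H]([C@@]1(C)CC[C@@H](C(C)(C)OC(C)=O)O1)[C@@H](O[Si](CC)(CC)CC)/C=C/C
F7 | step 13 | C10 allylic alcohol (epimers at C10) | C=CC(O)CC[C@@H]([C@@]1(C)CC[C@@H](C(C)(C)OC(C)=O)O1)[C@@H](O[Si](CC)(CC)CC)/C=C/C
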